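**Strategy.** The ten-membered ring is closed at C9–C10, exploiting the C8(O)–C9H2–C10(O) aldol retron that lies between the acyloxy carbon and the epoxide carbon of the carbocycle. A seco bromomethyl ketone (C8/C9) carrying the trans-fused α-methylene lactone, the Z-C4=C5 alkene and an α-silyloxy methyl ketone (C1/C10) is reduced by SmI2; the samarium enolate adds to the C10 ketone. One operation forms the ring and the tertiary C10 centre under Felkin–Anh control from C1; C10–OH then steers the C8 reduction and finally displaces a C1 mesylate to give the trans-epoxide. C3 comes from a reagent-controlled boron aldol, C1 from an Evans–Tishchenko reduction, C6/C7 from a chromium-catalysed allylation.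

Key step: step 14

Remark: atoms carry germacranolide numbers (C1/C10 epoxide carbons, C14 the methyl on C10; C3 acetoxy carbon; C4=C5 with C15 on C4; C6 lactone O–CH; C7; C8 isovaleryloxy carbon; C9 CH2; C11(=C13H2)–C12(=O) lactone). The target is taken as drawn, (1R,3S,4Z,6R,7R,8S,10R). tert-Butyl glyoxylate is assumed to be purchasable.

**Step 1**
Reactants: 1 (tert-butyldimethylsilyloxy)acetaldehyde; 2 methyl 2-[bis(2,2,2-trifluoroethoxy)phosphoryl]propanoate
Product: 3 methyl (2Z)-4-(tert-butyldimethylsilyloxy)-2-methylbut-2-enoate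
Conditions: KHMDS (KN(SiMe3)2), 18-crown-6, THF, −78 °C
Reagents that add atoms: none
Why: Still–Gennari modification of the Horner–Wadsworth–Emmons olefination; the trifluoroethyl phosphonate under dissociating conditions eliminates from the kinetic adduct and should give the (Z)-trisubstituted enoate that becomes C4=C5.

**Step 2**
Reactants: 3 methyl (2Z)-4-(tert-butyldimethylsilyloxy)-2-methylbut-2-enoate
Product: 4 (2Z)-4-(tert-butyldimethylsilyloxy)-2-methylbut-2-en-1-ol
Conditions: DIBAL-H (i-Bu2AlH), CH2Cl2, −78 °C; Rochelle salt work-up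
Reagents that add atoms: none
Why: DIBAL-H reduction of the enoate should give the allylic alcohol by hydride addition at the ester carbonyl without touching the silyl ether or the alkene geometry.

**Step 3**
Reactants: 4 (2Z)-4-(tert-butyldimethylsilyloxy)-2-methylbut-2-en-1-ol
Product: 5 (2Z)-4-(tert-butyldimethylsilyloxy)-2-methylbut-2-enal
Conditions: MnO2, CH2Cl2, rt
Reagents that add atoms: none
Why: MnO2 oxidises the allylic alcohol selectively under neutral heterogeneous conditions, so the (Z)-enal should form without isomerisation.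

**Step 4**
Reactants: 5 (2Z)-4-(tert-butyldimethylsilyloxy)-2-methylbut-2-enal; 6 3,3-dimethoxybutan-2-one
Product: 7 (5S,6Z)-8-(tert-butyldimethylsilyloxy)-5-hydroxy-2,2-dimethoxy-6-methyloct-6-en-3-one
Conditions: (+)-Ipc2BCl, Et3N, Et2O, 0 °C; then 5, −78 to −20 °C; H2O2, MeOH, pH 7 buffer
Reagents that add atoms: none
Why: Paterson boron aldol reaction; ketone 6 can enolise only at its methyl group, and the diisopinocampheyl ligands of the enol borinate (antipode chosen for attack on the aldehyde Si face, (+)-Ipc2BCl expected) set the (S)-carbinol at C3 by reagent control.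

**Step 5**
Reactants: 7 (5S,6Z)-8-(tert-butyldimethylsilyloxy)-5-hydroxy-2,2-dimethoxy-6-methyloct-6-en-3-one
Product: 8 (3S,5S,6Z)-8-(tert-butyldimethylsilyloxy)-3-hydroxy-2,2-dimethoxy-6-methyloct-6-en-5-yl acetate
Conditions: SmI2 (0.3 equiv), CH3CHO (8 equiv), THF, −10 °C
Reagents that add atoms: acetaldehyde, CC=O (the acetyl group on O3)
Why: Evans–Tishchenko reduction; the samarium-bound hemiacetal of the C3 hydroxyl and acetaldehyde delivers hydride intramolecularly to the ketone through a chair-like bicyclic transition state, setting the 1,3-anti (1S) alcohol and leaving the C3 oxygen as the acetate of the target.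

**Step 6**
Reactants: 8 (3S,5S,6Z)-8-(tert-butyldimethylsilyloxy)-3-hydroxy-2,2-dimethoxy-6-methyloct-6-en-5-yl acetate
Product: 9 (3S,5S,6Z)-3,8-bis(tert-butyldimethylsilyloxy)-2,2-dimethoxy-6-methyloct-6-en-5-yl acetate
Conditions: TBSOTf, 2,6-lutidine, CH2Cl2, −78 °C
Reagents that add atoms: tert-butyldimethylsilyl trifluoromethanesulfonate, CC(C)(C)[Si](C)(C)OS(=O)(=O)C(F)(F)F
Why: Silyl triflate silylation of the hindered secondary alcohol at low temperature, where the dimethyl ketal and the acetate are stable, installs the bulky non-chelating group needed later at C1.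

**Step 7**
Reactants: 9 (3S,5S,6Z)-3,8-bis(tert-butyldimethylsilyloxy)-2,2-dimethoxy-6-methyloct-6-en-5-yl acetate
Product: 10 (2Z,4S,6S)-6-(tert-butyldimethylsilyloxy)-1-hydroxy-3-methyl-7-oxooct-2-en-4-yl acetate
Conditions: TsOH·H2O (10 mol %), acetone/H2O (9:1), 0 °C to rt
Reagents that add atoms: water, O (carbonyl oxygen at C10)
Why: Mild aqueous acid hydrolyses the acyclic dimethyl ketal and the unhindered primary allylic silyl ether, while the hindered secondary silyl ether next to the new ketone and the acetate should survive.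

**Step 8**
Reactants: 10 (2Z,4S,6S)-6-(tert-butyldimethylsilyloxy)-1-hydroxy-3-methyl-7-oxooct-2-en-4-yl acetate
Product: 11 (2Z,4S,6S)-6-(tert-butyldimethylsilyloxy)-3-methyl-1,7-dioxooct-2-en-4-yl acetate
Conditions: MnO2, CH2Cl2, rt
Reagents that add atoms: none
Why: MnO2 oxidation of the primary allylic alcohol should give the (Z)-enal chemoselectively, the ketone, acetate and silyl ether being inert.

**Step 9**
Reactants: 12 methyl acrylate; 13 tert-butyl glyoxylate
Product: 14 4-tert-butyl 1-methyl 3-hydroxy-2-methylidenebutanedioate (racemic)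
Conditions: DABCO (20 mol %), THF, rt
Reagents that add atoms: none
Why: Morita–Baylis–Hillman reaction; the DABCO–acrylate zwitterion adds to the electrophilic glyoxylate and releases the amine to give the allylic alcohol.

**Step 10**
Reactants: 14 4-tert-butyl 1-methyl 3-hydroxy-2-methylidenebutanedioate
Product: 15 4-tert-butyl 1-methyl (2Z)-2-(bromomethyl)but-2-enedioate
Conditions: NBS, Me2S, CH2Cl2, 0 °C
Reagents that add atoms: N-bromosuccinimide, O=C1CCC(=O)N1Br
Why: Corey–Kim-type activation of the Baylis–Hillman alcohol and SN2′ attack of bromide give the rearranged primary allylic bromide under neutral conditions that spare the tert-butyl ester; its E/Z composition is irrelevant for the next step.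

**Step 11**
Reactants: 11 (2Z,4S,6S)-6-(tert-butyldimethylsilyloxy)-3-methyl-1,7-dioxooct-2-en-4-yl acetate; 15 4-tert-butyl 1-methyl (2Z)-2-(bromomethyl)but-2-enedioate
Product: 17 tert-butyl (2R,3S)-2-[(1Z,3S,5S)-3-acetoxy-5-(tert-butyldimethylsilyloxy)-2-methyl-6-oxohept-1-en-1-yl]-4-methylidene-5-oxooxolane-3-carboxylate, via trimethylsilyl ether adduct 16 (not isolated)
Conditions: CrCl2 (10 mol %), chiral 1,8-bis(oxazolinyl)carbazole ligand (10 mol %, enantiomer selected for Si-face attack), DIPEA (30 mol %), Mn powder, TMSCl, THF, rt; then 0.5 M HCl, THF, 0 °C; TsOH·H2O (cat.), CH2Cl2, rt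
Reagents that add atoms: chlorotrimethylsilane, C[Si](C)(C)Cl (silyl ether of intermediate 16 only)
Why: Nozaki–Hiyama–Kishi-type catalytic asymmetric 2-(alkoxycarbonyl)allylation; the ligated trivalent chromium allyl (E and Z bromide converge on one equilibrating species) adds through a chair transition state to the aldehyde (not the ketone) on its Si face to set (6R) with the anti C7 relationship, and acid-promoted lactonisation gives the trans α-methylene lactone, any cis isomer being correctable by epimerisation at the acidic C7–H.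

**Step 12**
Reactants: 17 tert-butyl lactone ester
Product: 18 (2R,3S)-2-[(1Z,3S,5S)-3-acetoxy-5-(tert-butyldimethylsilyloxy)-2-methyl-6-oxohept-1-en-1-yl]-4-methylidene-5-oxooxolane-3-carboxylic acid
Conditions: TFA/CH2Cl2 (1:4), 0 °C
Reagents that add atoms: none
Why: Acidolysis cleaves the tert-butyl ester through the tert-butyl cation (isobutene), while the lactone, the acetate and the electron-poor α-keto silyl ether should persist.

**Step 13**
Reactants: 18 lactone carboxylic acid
Product: 21 (1Z,3S,5S)-1-[(2R,3S)-3-(2-bromoacetyl)-4-methylidene-5-oxooxolan-2-yl]-5-(tert-butyldimethylsilyloxy)-2-methyl-6-oxohept-1-en-3-yl acetate, via acid chloride 19 (not isolated), via diazoketone 20 (not isolated)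
Conditions: (COCl)2, DMF (cat.), CH2Cl2, 0 °C; CH2N2 (2.2 equiv), Et2O, −20 °C; 48 % aq. HBr, −20 to 0 °C
Reagents that add atoms: diazomethane, C=[N+]=[N-] (C9); hydrogen bromide, Br; oxalyl chloride, O=C(Cl)C(=O)Cl (chlorine of intermediate 19 only)
Why: Acid chloride formation, acylation of diazomethane (first stage of the Arndt–Eistert sequence, fast at −20 °C relative to dipolar cycloaddition onto the α-methylene lactone) and hydrobromination of the diazoketone place bromine regiospecifically on C9.

**Step 14**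
Reactants: 21 seco bromomethyl ketone
Product: 23 (1S,3S,4Z,6R,7S,10R)-3-acetoxy-1-(tert-butyldimethylsilyloxy)-10-hydroxy-8-oxogermacra-4,11(13)-dien-12,6-olide, via samarium enolate 22 (not isolated)
Conditions: SmI2 (2.5 equiv), THF, −78 °C, 21 added over 4 h (final 0.002 M); sat. aq. NH4Cl at −78 °C
Reagents that add atoms: none
Why: SmI2 (two single-electron transfers) cleaves the C9–Br bond of the bromomethyl ketone far faster than it touches the α-silyloxy ketone, the enoate or the allylic esters, giving the C8 samarium enolate 22 regiospecifically at C9, which adds to the C10 methyl ketone. The closest known reaction type is the SmI2-promoted intramolecular Reformatsky/aldol cyclisation of α-bromo ketones and esters to eight- to fourteen-membered rings, in which oxophilic trivalent samarium templates enolate and carbonyl. The ten-membered carbocycle closes in the (enolendo) 10-exo-trig mode, helped by high dilution and by the turn that the trans-lactone and the Z-C4=C5 alkene impose on the chain. The new stereocentre C10 is controlled by the adjacent C1 centre: in the polar Felkin–Anh transition state the bulky, non-chelating C1–OTBS bond lies anti to the incoming C9 and the nucleophile passes C1–H, which should give (10R), the C1/C10 relationship that becomes the trans-epoxide after inversion at C1. The step needs chemoselectivity (C–Br reduction only; the ketone, not the lactone carbonyl, as acceptor), site selectivity (C9 and not C7 as nucleophile, fixed by the position of bromine) and facial selectivity at C10 (secured by the silyl ether, which suppresses chelation). The aldolate is quenched cold at neutral pH so that retro-aldol cleavage and elimination of the C6 oxygen are avoided.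

**Step 15**
Reactants: 23 macrocyclic β-hydroxy ketone
Product: 24 (1S,3S,4Z,6R,7R,8S,10R)-3-acetoxy-1-(tert-butyldimethylsilyloxy)-8,10-dihydroxygermacra-4,11(13)-dien-12,6-olide
Conditions: Et2BOMe, THF/MeOH (4:1), −78 °C; NaBH4, −78 °C; AcOH, then MeOH co-evaporation
Reagents that add atoms: none
Why: Narasaka–Prasad reduction; Et2BOMe ties the C10 hydroxyl and the C8 ketone into a six-membered boron chelate and external hydride attacks axially, which should set the 1,3-syn (8S) carbinol from the C10 centre without reducing the lactone or the acrylate.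

**Step 16**
Reactants: 24 syn-1,3-diol
Product: 25 (1S,3S,4Z,6R,7R,8S,10R)-3-acetoxy-1-(tert-butyldimethylsilyloxy)-10-hydroxy-8-(3-methylbutanoyloxy)germacra-4,11(13)-dien-12,6-olide
Conditions: 3-methylbutanoic anhydride, DMAP (cat.), pyridine, CH2Cl2, 0 °C to rt
Reagents that add atoms: 3-methylbutanoic anhydride, CC(C)CC(=O)OC(=O)CC(C)C
Why: DMAP-catalysed acyl transfer esterifies the secondary C8 hydroxyl, the tertiary C10 hydroxyl being too hindered to react.

**Step 17**
Reactants: 25 C8 isovalerate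
Product: 26 (1S,3S,4Z,6R,7R,8S,10R)-3-acetoxy-1,10-dihydroxy-8-(3-methylbutanoyloxy)germacra-4,11(13)-dien-12,6-olide
Conditions: HF·pyridine, pyridine, THF, 0 °C to rt
Reagents that add atoms: none
Why: Buffered HF·pyridine cleaves the Si–O bond (fluoride-driven desilylation) without hydrolysing the esters or the lactone, freeing the C1 hydroxyl before any epoxide is present.

**Step 18**
Reactants: 26 C1,C10-diol
Product: 28 (1R,3S,4Z,6R,7R,8S,10R)-3-acetoxy-1,10-epoxy-8-(3-methylbutanoyloxy)germacra-4,11(13)-dien-12,6-olide (CNP0157657.1), via C1 mesylate 27 (not isolated)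
Conditions: MsCl, Et3N, CH2Cl2, −20 °C; then DBU, rt
Reagents that add atoms: methanesulfonyl chloride, CS(=O)(=O)Cl (sulfonate of intermediate 27 only)
Why: Selective mesylation of the secondary C1 hydroxyl followed by intramolecular Williamson etherification by the tertiary C10 alkoxide (3-exo-tet, SN2 with inversion at C1) should close the trans-epoxide with (1R,10R) configuration.

**Compound list**
1 | (tert-butyldimethylsilyloxy)acetaldehyde | O=CCO[Si](C)(C)C(C)(C)C | starting material
2 | methyl 2-[bis(2,2,2-trifluoroethoxy)phosphoryl]propanoate | COC(=O)C(C)P(=O)(OCC(F)(F)F)OCC(F)(F)F | starting material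
3 | methyl (2Z)-4-(tert-butyldimethylsilyloxy)-2-methylbut-2-enoate | COC(=O)/C(C)=C\CO[Si](C)(C)C(C)(C)C | intermediate
4 | (2Z)-4-(tert-butyldimethylsilyloxy)-2-methylbut-2-en-1-ol | OC/C(C)=C\CO[Si](C)(C)C(C)(C)C | intermediate
5 | (2Z)-4-(tert-butyldimethylsilyloxy)-2-methylbut-2-enal | O=C/C(C)=C\CO[Si](C)(C)C(C)(C)C | intermediate
6 | 3,3-dimethoxybutan-2-one | CC(=O)C(C)(OC)OC | starting material
7 | (5S,6Z)-8-(tert-butyldimethylsilyloxy)-5-hydroxy-2,2-dimethoxy-6-methyloct-6-en-3-one | CC(C)(C)[Si](C)(C)OC/C=C(/C)[C@@H](O)CC(=O)C(C)(OC)OC | intermediate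
8 | (3S,5S,6Z)-8-(tert-butyldimethylsilyloxy)-3-hydroxy-2,2-dimethoxy-6-methyloct-6-en-5-yl acetate | CC(C)(C)[Si](C)(C)OC/C=C(/C)[C@@H](OC(C)=O)C[C@H](O)C(C)(OC)OC | intermediate
9 | (3S,5S,6Z)-3,8-bis(tert-butyldimethylsilyloxy)-2,2-dimethoxy-6-methyloct-6-en-5-yl acetate | CC(C)(C)[Si](C)(C)OC/C=C(/C)[C@@H](OC(C)=O)C[C@H](O[Si](C)(C)C(C)(C)C)C(C)(OC)OC | intermediate
10 | (2Z,4S,6S)-6-(tert-butyldimethylsilyloxy)-1-hydroxy-3-methyl-7-oxooct-2-en-4-yl acetate | OC/C=C(/C)[C@@H](OC(C)=O)C[C@H](O[Si](C)(C)C(C)(C)C)C(C)=O | intermediate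
11 | (2Z,4S,6S)-6-(tert-butyldimethylsilyloxy)-3-methyl-1,7-dioxooct-2-en-4-yl acetate | O=C/C=C(/C)[C@@H](OC(C)=O)C[C@H](O[Si](C)(C)C(C)(C)C)C(C)=O | intermediate
12 | methyl acrylate | C=CC(=O)OC | starting material
13 | tert-butyl glyoxylate | O=CC(=O)OC(C)(C)C | starting material
14 | 4-tert-butyl 1-methyl 3-hydroxy-2-methylidenebutanedioate (racemic) | C=C(C(=O)OC)C(O)C(=O)OC(C)(C)C | intermediate
15 | 4-tert-butyl 1-methyl (2Z)-2-(bromomethyl)but-2-enedioate | COC(=O)/C(CBr)=C/C(=O)OC(C)(C)C | intermediate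
16 | 4-tert-butyl 1-methyl (3S)-3-[(1R,2Z,4S,6S)-4-acetoxy-6-(tert-butyldimethylsilyloxy)-3-methyl-7-oxo-1-(trimethylsilyloxy)oct-2-en-1-yl]-2-methylidenebutanedioate | COC(=O)C(=C)[C@H](C(=O)OC(C)(C)C)[C@H](O[Si](C)(C)C)/C=C(/C)[C@@H](OC(C)=O)C[C@H](O[Si](C)(C)C(C)(C)C)C(C)=O | intermediate
17 | tert-butyl (2R,3S)-2-[(1Z,3S,5S)-3-acetoxy-5-(tert-butyldimethylsilyloxy)-2-methyl-6-oxohept-1-en-1-yl]-4-methylidene-5-oxooxolane-3-carboxylate | C=C1C(=O)O[C@H](/C=C(/C)[C@@H](OC(C)=O)C[C@H](O[Si](C)(C)C(C)(C)C)C(C)=O)[C@H]1C(=O)OC(C)(C)C | intermediate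
18 | (2R,3S)-2-[(1Z,3S,5S)-3-acetoxy-5-(tert-butyldimethylsilyloxy)-2-methyl-6-oxohept-1-en-1-yl]-4-methylidene-5-oxooxolane-3-carboxylic acid | C=C1C(=O)O[C@H](/C=C(/C)[C@@H](OC(C)=O)C[C@H](O[Si](C)(C)C(C)(C)C)C(C)=O)[C@H]1C(=O)O | intermediate
19 | (2R,3S)-2-[(1Z,3S,5S)-3-acetoxy-5-(tert-butyldimethylsilyloxy)-2-methyl-6-oxohept-1-en-1-yl]-4-methylidene-5-oxooxolane-3-carbonyl chloride | C=C1C(=O)O[C@H](/C=C(/C)[C@@H](OC(C)=O)C[C@H](O[Si](C)(C)C(C)(C)C)C(C)=O)[C@H]1C(=O)Cl | intermediate
20 | (1Z,3S,5S)-5-(tert-butyldimethylsilyloxy)-1-[(2R,3S)-3-(2-diazoacetyl)-4-methylidene-5-oxooxolan-2-yl]-2-methyl-6-oxohept-1-en-3-yl acetate | C=C1C(=O)O[C@H](/C=C(/C)[C@@H](OC(C)=O)C[C@H](O[Si](C)(C)C(C)(C)C)C(C)=O)[C@H]1C(=O)C=[N+]=[N-] | intermediate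
21 | (1Z,3S,5S)-1-[(2R,3S)-3-(2-bromoacetyl)-4-methylidene-5-oxooxolan-2-yl]-5-(tert-butyldimethylsilyloxy)-2-methyl-6-oxohept-1-en-3-yl acetate | C=C1C(=O)O[C@H](/C=C(/C)[C@@H](OC(C)=O)C[C@H](O[Si](C)(C)C(C)(C)C)C(C)=O)[C@H]1C(=O)CBr | intermediate
22 | diiodosamarium enolate of 21 (O-bound at C8, C8=C9H2) | C=C1C(=O)O[C@H](/C=C(/C)[C@@H](OC(C)=O)C[C@H](O[Si](C)(C)C(C)(C)C)C(C)=O)[C@H]1C(=C)O[Sm](I)I | intermediate
23 | (1S,3S,4Z,6R,7S,10R)-3-acetoxy-1-(tert-butyldimethylsilyloxy)-10-hydroxy-8-oxogermacra-4,11(13)-dien-12,6-olide | C=C1C(=O)O[C@@H]2/C=C(/C)[C@@H](OC(C)=O)C[C@H](O[Si](C)(C)C(C)(C)C)[C@](C)(O)CC(=O)[C@@H]12 | intermediate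
24 | (1S,3S,4Z,6R,7R,8S,10R)-3-acetoxy-1-(tert-butyldimethylsilyloxy)-8,10-dihydroxygermacra-4,11(13)-dien-12,6-olide | C=C1C(=O)O[C@@H]2/C=C(/C)[C@@H](OC(C)=O)C[C@H](O[Si](C)(C)C(C)(C)C)[C@](C)(O)C[C@H](O)[C@@H]12 | intermediate
25 | (1S,3S,4Z,6R,7R,8S,10R)-3-acetoxy-1-(tert-butyldimethylsilyloxy)-10-hydroxy-8-(3-methylbutanoyloxy)germacra-4,11(13)-dien-12,6-olide | C=C1C(=O)O[C@@H]2/C=C(/C)[C@@H](OC(C)=O)C[C@H](O[Si](C)(C)C(C)(C)C)[C@](C)(O)C[C@H](OC(=O)CC(C)C)[C@@H]12 | intermediate
26 | (1S,3S,4Z,6R,7R,8S,10R)-3-acetoxy-1,10-dihydroxy-8-(3-methylbutanoyloxy)germacra-4,11(13)-dien-12,6-olide | C=C1C(=O)O[C@@H]2/C=C(/C)[C@@H](OC(C)=O)C[C@H](O)[C@](C)(O)C[C@H](OC(=O)CC(C)C)[C@@H]12 | intermediate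
27 | (1S,3S,4Z,6R,7R,8S,10R)-3-acetoxy-10-hydroxy-1-(methanesulfonyloxy)-8-(3-methylbutanoyloxy)germacra-4,11(13)-dien-12,6-olide | C=C1C(=O)O[C@@H]2/C=C(/C)[C@@H](OC(C)=O)C[C@H](OS(C)(=O)=O)[C@](C)(O)C[C@H](OC(=O)CC(C)C)[C@@H]12 | intermediate
28 | (1R,3S,4Z,6R,7R,8S,10R)-3-acetoxy-1,10-epoxy-8-(3-methylbutanoyloxy)germacra-4,11(13)-dien-12,6-olide (CNP0157657.1) | C=C1C(=O)O[C@@H]2/C=C(/C)[C@@H](OC(C)=O)C[C@H]3O[C@]3(C)C[C@H](OC(=O)CC(C)C)[C@@H]12 | target

**Step count and risks**
Total step count: 18. Longest linear sequence: 16 steps (steps 1–8 and 11–18); steps 9–10 make the allyl bromide branch.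

The three steps most likely to fail:

1. Step 14 (ring closure). What may go wrong: protonation of the samarium enolate before it reaches the C10 ketone, intermolecular aldol addition outrunning the ten-membered ring closure, or chelation of trivalent samarium by the C1 oxygen eroding the Felkin–Anh facial preference at C10. Fallback: the metal enolate is replaced by a neutral enol silane and the addition is run under Lewis acid activation. Setting out from bromoketone 21, reductive silylation (Zn, TMSCl, TMEDA, Et2O) should give the trimethylsilyl enol ether F1. An intramolecular Mukaiyama aldol addition (BF3·OEt2, CH2Cl2, −78 °C, high dilution; open, non-chelated transition state) then closes C9–C10, and aqueous work-up comes back to the route at 23.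

2. Step 11 (lactone annulation). What may go wrong: insufficient enantiofacial discrimination of the (Z)-enal by the chiral chromium allyl, or leakage to the syn adduct with the doubly activated allyl bromide. Fallback: auxiliary control in place of catalyst control. Setting out from aldehyde 11, an Evans syn-aldol addition is run with the dibutylboron dienolate of the itaconate imide F2 (prepared from (S)-4-benzyloxazolidin-2-one and itaconic acid 1-methyl ester; Bu2BOTf, i-Pr2NEt, CH2Cl2, −78 °C). Reaction at the α-carbon should give the syn adduct F3, acid (TsOH, CH2Cl2) closes the lactone to the lactone imide F4, and LiOH/H2O2 (THF/H2O, 0 °C) removes the auxiliary to come back at acid 18.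

3. Step 15 (C8 reduction). What may go wrong: hydride attack on the face of the medium-ring ketone dictated by the ring conformation and not by the boron chelate, giving the C8 epimer. Fallback: the opposite diastereomer is made on purpose and inverted while the ester is installed. Setting out from 23, Evans–Saksena reduction (Me4NBH(OAc)3, MeCN/AcOH, −20 °C; intramolecular hydride delivery from the C10-bound acetoxyborohydride) should give the 1,3-anti diol F5. A Mitsunobu esterification with 3-methylbutanoic acid (PPh3, DIAD, toluene) then inverts C8 and comes back at isovalerate 25.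

**Further compounds**
F1 | step 14 | (1Z,3S,5S)-5-(tert-butyldimethylsilyloxy)-2-methyl-1-{(2R,3S)-4-methylidene-5-oxo-3-[1-(trimethylsilyloxy)ethenyl]oxolan-2-yl}-6-oxohept-1-en-3-yl acetate | C=C1C(=O)O[C@H](/C=C(/C)[C@@H](OC(C)=O)C[C@H](O[Si](C)(C)C(C)(C)C)C(C)=O)[C@H]1C(=C)O[Si](C)(C)C
F2 | step 11 | (S)-4-benzyl-3-[3-(methoxycarbonyl)but-3-enoyl]oxazolidin-2-one | COC(=O)C(=C)CC(=O)N1[C@@H](Cc2ccccc2)COC1=O
F3 | step 11 | methyl (3S,4R,5Z,7S,9S)-7-acetoxy-3-[(S)-4-benzyl-2-oxooxazolidine-3-carbonyl]-9-(tert-butyldimethylsilyloxy)-4-hydroxy-6-methyl-2-methylidene-10-oxoundec-5-enoate (Evans syn adduct) | COC(=O)C(=C)[C@H](C(=O)N1[C@@H](Cc2ccccc2)COC1=O)[C@H](O)/C=C(/C)[C@@H](OC(C)=O)C[C@H](O[Si](C)(C)C(C)(C)C)C(C)=O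
F4 | step 11 | (1Z,3S,5S)-1-{(2R,3S)-3-[(S)-4-benzyl-2-oxooxazolidine-3-carbonyl]-4-methylidene-5-oxooxolan-2-yl}-5-(tert-butyldimethylsilyloxy)-2-methyl-6-oxohept-1-en-3-yl acetate | C=C1C(=O)O[C@H](/C=C(/C)[C@@H](OC(C)=O)C[C@H](O[Si](C)(C)C(C)(C)C)C(C)=O)[C@H]1C(=O)N1[C@@H](Cc2ccccc2)COC1=O
F5 | step 15 | (1S,3S,4Z,6R,7R,8R,10R)-3-acetoxy-1-(tert-butyldimethylsilyloxy)-8,10-dihydroxygermacra-4,11(13)-dien-12,6-olide (1,3-anti diol, C8 epimer of 24) | C=C1C(=O)O[C@@H]2/C=C(/C)[C@@H](OC(C)=O)C[C@H](O[Si](C)(C)C(C)(C)C)[C@](C)(O)C[C@@H](O)[C@@H]12
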